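The red run ended with about half as much bis adduct as single product, while the violet run ended with more bis adduct than single product, so I looked for one number that would order such flasks.

| flask | starting material | reagent | remark | time |
|---|---|---|---|---|
| ochre | 43 mM | 47.3 mM | run made earlier |  |
| violet | 22 mM | 47.3 mM | run made earlier |  |
| red | 86 mM | 47.3 mM | run made earlier |  |
| amber | 43 mM | 95 mM | run made earlier |  |
| theta | 43 mM (fed, over 10 min) | 47.3 mM | all else is in the flask from the start; the feed brings no volume worth counting | 15 min |
| beta | 43 mM | 47.3 mM (fed, over 10 min) | all else is in the flask from the start; the feed brings no volume worth counting | 15 min |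
| delta | 43 mM | 47.3 mM | everything together at the start | 15 min |
| epsilon | 43 mM (in portions, 4, over 10 min) | 47.3 mM | first portion at the start, last at 10 min | 15 min |

- ochre (time / min: single product / %, bis adduct / %): 1.33: 9.6, 1.7; 2.50: 14.7, 6.4; 4.00: 17.8, 11.0; 5.00: 17.8, 9.0; 6.00: 17.2, 12.7; 8.00: 15.7, 15.5; 10.0: 16.4, 14.6
- violet (time / min: single product / %, bis adduct / %): 0.833: 9.9, 2.9; 2.50: 16.6, 8.2; 4.00: 16.8, 10.9; 6.00: 17.8, 17.0; 10.0: 19.0, 20.3; 12.0: 16.8, 22.6; 15.0: 17.7, 25.4
- red (time / min: single product / %, bis adduct / %): 1.33: 11.8, 2.1; 2.00: 12.0, 4.3; 3.00: 13.1, 6.5; 4.00: 13.3, 6.7; 6.00: 14.8, 8.4; 10.0: 15.1, 8.7; 15.0: 14.1, 7.6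
- amber (time / min: single product / %, bis adduct / %): 3.00: 19.4, 15.0; 6.00: 18.2, 23.4; 10.0: 17.7, 27.0; 12.0: 17.5, 29.4; 15.0: 16.2, 29.8

(each reading ± 1 percentage point)

* the flask that comes out highest in share of single product in single product plus bis adduct, or "all alike" when all lie within 1.5 percentage points (theta / beta / delta / epsilon / all alike)
* share of single product in single product plus bis adduct at the end, theta
* share of single product in single product plus bis adduct at the end, beta
* share of single product in single product plus bis adduct at the end, delta
* share of single product in single product plus bis adduct at the end, epsilon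



1. My bench rule treated bis adduct as a correction to single product. Let x be the fraction of the charge found as single product plus bis adduct. I expected the ratio of bis adduct to single product to rise in step with x, and I called that ratio divided by x the bis slope, g. The share of single product is then 1/(1 + g·x).

2. The last ochre reading gave x = 31.0 % and a ratio of 0.890, so I read g = 2.87.

3. The border showed in the other runs. The last red reading gave a slope of 2.48 and the last amber reading 4.00, a ratio of 1.61, so the slope is not constant. At x = 1/g = 34.8 % the correction equals the main term, and I trusted the rule only below that.

4. Delta has ochre's charges, but ochre's last reading stands at 10.0 min and delta is asked at 15 min. Ochre's share at that reading was 52.9 %, and I held it as a reading for that earlier time, not as delta's share at its end.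

5. Violet's charge is half of theta's, which is what theta has received at the middle of its feed, so I took violet as theta's stand-in. The product violet made is x = 22.1 % of theta's charge, below the border. My share for theta was 61.2 %. I made no reckoning for beta or epsilon.

6. The forecast named theta highest, with theta 61 %, beta 44 %, delta 52 % and epsilon 57 %: “Fed starting material arrives late and meets little reagent”.

Theta came out highest at 62.4 %, against 46.5 % for beta, 48.8 % for delta and 55.6 % for epsilon. At the end theta also held 4.41 % of other mono adduct. Theta's own x was 18.6 %, and g turns that into 65.2 %, which is 2.7 percentage points above the computed share.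

    starting material + reagent → other mono adduct (k = 0.929 M⁻¹ min⁻¹)
    reagent + single product → bis adduct (k = 9.03 M⁻¹ min⁻¹)
    2 reagent → self-condensation product (k = 4.12 M⁻¹ min⁻¹)
    starting material + reagent ⇌ single product (K = 210 M⁻¹, k = 3.62 M⁻¹ min⁻¹)
    reagent + other mono adduct → bis adduct (k = 3.25 M⁻¹ min⁻¹)
    starting material + single product → side product (k = 0.122 M⁻¹ min⁻¹)

The neighbour of theta charged with 190 mM of reagent reached x = 24.7 %, for which g gives 58.5 %. The computed share for that neighbour is 51.3 %.

The numbers in the tables come from a simulation on assumed constants; the scatter is artificial.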